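The lactone ring is disconnected at its ring O–C6 bond and its C7=C11 double bond. One operation joins a (6S)-α-mesyloxy ketone to 3-acetoxy-2-(diethoxyphosphoryl)propanoic acid: carboxylate SN2 at C6 with inversion, then intramolecular Horner–Wadsworth–Emmons olefination of the C7 ketone. It exploits the C6–C7 edge shared by the butenolide and the ten-membered ring as a 1,2-dielectrophile, C6 being activated by the C7 carbonyl and the C4=C5 alkene. The acyclic precursor comes from a six-membered lactone made by ring-closing metathesis, which fixes the Z C4=C5 geometry; the carbocycle is closed afterwards by a Nozaki–Hiyama–Kishi reaction.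

Key step: step 15

Remark (locants): germacrane numbering of the target is used throughout: C1 ketone, C2 methylene, C3 acetoxy methine, C4(C15 methyl)=C5, C6 lactone methine, C7=C11 butenolide alkene, C8 and C9 methylenes, C10 with exocyclic methylene C14, C12 lactone carbonyl, C13 acetoxymethyl carbon.

Remark (assumption): compounds 1, 2, 6, 13 and 20, bromomethyl acetate and 2,3-dibromopropene are taken as purchasable.

Step 1
Reactants: 1 ethyl 3,3-diethoxypropanoate; 2 isopropenylmagnesium bromide
Product: 4 (±)-1,1-diethoxy-4-methylpent-4-en-3-ol, via 3,3-diethoxypropanal 3 (not isolated)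
Conditions: iBu2AlH (DIBAL-H, 1.05 equiv), CH2Cl2, −78 °C; then 2 (1.5 equiv, THF), −78 → 0 °C; aq. potassium sodium tartrate work-up
Reagents that add atoms: none
Why: Half-reduction of the ester gives an aluminium hemiacetal that releases the aldehyde to the Grignard reagent in the same flask (one-pot ester reduction–Grignard addition); the carbinol forms racemic and is resolved in step 2.

Step 2
Reactants: 4 (±)-1,1-diethoxy-4-methylpent-4-en-3-ol
Product: 5 (S)-1,1-diethoxy-4-methylpent-4-en-3-ol
Conditions: Ti(OiPr)4 (0.2 equiv), D-(−)-diisopropyl tartrate (0.25 equiv), t-BuOOH (0.55 equiv), 4 Å MS, CH2Cl2, −20 °C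
Reagents that add atoms: none
Why: Sharpless kinetic resolution, in which the D-tartrate catalyst should epoxidise the (R)-enantiomer of this 2-substituted secondary allylic alcohol much faster, so that the (S)-alcohol (the C3 stereocentre) is recovered as the unreacted half.

Step 3
Reactants: 6 (S)-3-hydroxydihydrofuran-2(3H)-one
Product: 7 (S)-3-[(tert-butyldimethylsilyl)oxy]dihydrofuran-2(3H)-one
Conditions: TBSCl, imidazole, DMF, rt
Reagents that add atoms: tert-butyldimethylsilyl chloride, CC(C)(C)[Si](C)(C)Cl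
Why: Imidazole-promoted silyl ether formation protects the future C6 oxygen without touching the stereocentre.

Step 4
Reactants: 7 (S)-3-[(tert-butyldimethylsilyl)oxy]dihydrofuran-2(3H)-one
Product: 8 (S)-2-[(tert-butyldimethylsilyl)oxy]-4-(phenylselanyl)butanoic acid
Conditions: (PhSe)2 (0.55 equiv), NaH, THF, reflux; then 7, 18-crown-6 (0.1 equiv), THF/DMF, 80 °C; then 1 M HCl to pH 3, 0 °C
Reagents that add atoms: diphenyl diselenide, c1ccc(cc1)[Se][Se]c1ccccc1
Why: The soft selenolate opens the γ-lactone by SN2 at the O–CH2 carbon (alkyl–oxygen cleavage), which leaves the silyloxy-bearing stereocentre untouched.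

Step 5
Reactants: 8 (S)-2-[(tert-butyldimethylsilyl)oxy]-4-(phenylselanyl)butanoic acid
Product: 10 (S)-2-[(tert-butyldimethylsilyl)oxy]but-3-enoic acid, via selenoxide 9 (not isolated)
Conditions: H2O2 (30% aq., 2 equiv), THF, 0 °C; then iPr2NH (2 equiv), 1,2-dichloroethane, 70 °C
Reagents that add atoms: none
Why: Selenide oxidation and selenoxide syn-elimination can only take a hydrogen from the single β-carbon, so the terminal vinyl group (C5) should form without involving the α-stereocentre.

Step 6
Reactants: 5 (S)-1,1-diethoxy-4-methylpent-4-en-3-ol; 10 (S)-2-[(tert-butyldimethylsilyl)oxy]but-3-enoic acid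
Product: 11 (S)-1,1-diethoxy-4-methylpent-4-en-3-yl (S)-2-[(tert-butyldimethylsilyl)oxy]but-3-enoate
Conditions: EDC·HCl (1.3 equiv), DMAP (0.1 equiv), CH2Cl2, 0 °C → rt
Reagents that add atoms: none
Why: Carbodiimide (Steglich-type) esterification at low DMAP loading joins the two chiral fragments through the C3 oxygen and the C7 carboxyl carbon without touching either stereocentre.

Step 7
Reactants: 11 (S)-1,1-diethoxy-4-methylpent-4-en-3-yl (S)-2-[(tert-butyldimethylsilyl)oxy]but-3-enoate
Product: 12 (3S,6S)-3-[(tert-butyldimethylsilyl)oxy]-6-(2,2-diethoxyethyl)-5-methyl-3,6-dihydro-2H-pyran-2-one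
Conditions: second-generation Grubbs catalyst (5 mol%), 1,4-benzoquinone (10 mol%), toluene (0.01 M), 80 °C
Reagents that add atoms: none
Why: Ring-closing metathesis of the vinyl and isopropenyl groups closes a six-membered lactone, whose ring size forces C3 and C6 cis on the new trisubstituted C4=C5 alkene (the Z geometry of the target).

Step 8
Reactants: 13 3-bromobut-3-en-1-ol
Product: 14 2,4-dibromobut-1-ene
Conditions: CBr4, PPh3, CH2Cl2, 0 °C
Reagents that add atoms: carbon tetrabromide, BrC(Br)(Br)Br
Why: Appel bromination converts the primary alcohol into the alkyl bromide and leaves the vinyl bromide untouched.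

Step 9
Reactants: 12 (3S,6S)-3-[(tert-butyldimethylsilyl)oxy]-6-(2,2-diethoxyethyl)-5-methyl-3,6-dihydro-2H-pyran-2-one; 14 2,4-dibromobut-1-ene
Product: 16 (3S,4Z,6S)-10-bromo-6-[(tert-butyldimethylsilyl)oxy]-1,1-diethoxy-3-hydroxy-4-methylundeca-4,10-dien-7-one, via bromobutenyl Grignard reagent 15 (not isolated)
Conditions: 14, Mg, Et2O, 0 °C → rt; anhydrous CeCl3, THF, −78 °C; then 12, −78 °C; aq. NH4Cl
Reagents that add atoms: none
Why: Magnesium should insert into the alkyl bromide in preference to the vinyl bromide, and the derived organocerium reagent should add once to the lactone carbonyl without enolising it (organometallic mono-addition to a lactone), the chelated tetrahedral intermediate collapsing on work-up to free the C3 hydroxyl and the C7 ketone.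

Step 10
Reactants: 16 (3S,4Z,6S)-10-bromo-6-[(tert-butyldimethylsilyl)oxy]-1,1-diethoxy-3-hydroxy-4-methylundeca-4,10-dien-7-one
Product: 17 (3S,4Z,6S)-10-bromo-6-[(tert-butyldimethylsilyl)oxy]-1,1-diethoxy-4-methyl-7-oxoundeca-4,10-dien-3-yl acetate
Conditions: Ac2O, pyridine, DMAP (cat.), CH2Cl2, 0 °C
Reagents that add atoms: acetic anhydride, CC(=O)OC(C)=O
Why: Nucleophile-catalysed acetylation installs the C3 acetate; any six-membered lactol form equilibrates through the open chain, whose secondary hydroxyl should be acylated far faster than the tertiary lactol hydroxyl.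

Step 11
Reactants: 17 (3S,4Z,6S)-10-bromo-6-[(tert-butyldimethylsilyl)oxy]-1,1-diethoxy-4-methyl-7-oxoundeca-4,10-dien-3-yl acetate
Product: 18 (3S,4Z,6S)-10-bromo-1,1-diethoxy-6-hydroxy-4-methyl-7-oxoundeca-4,10-dien-3-yl acetate
Conditions: HF·pyridine, pyridine, THF, 0 °C → rt
Reagents that add atoms: none
Why: Buffered fluoride desilylation is non-basic, so the enolisable α-keto, allylic C6 stereocentre, the acetal and the acetate should survive.

Step 12
Reactants: 18 (3S,4Z,6S)-10-bromo-1,1-diethoxy-6-hydroxy-4-methyl-7-oxoundeca-4,10-dien-3-yl acetate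
Product: 19 (3S,4Z,6S)-10-bromo-1,1-diethoxy-4-methyl-6-[(methylsulfonyl)oxy]-7-oxoundeca-4,10-dien-3-yl acetate
Conditions: MsCl (1.2 equiv), Et3N (1.5 equiv), CH2Cl2, −40 °C; used at once
Reagents that add atoms: methanesulfonyl chloride, CS(=O)(=O)Cl
Why: O-Sulfonylation turns the C6 hydroxyl into a leaving group with retention, since no bond to C6 is broken.

Step 13
Reactants: 20 tert-butyl 2-(diethoxyphosphoryl)acetate
Product: 21 tert-butyl 3-acetoxy-2-(diethoxyphosphoryl)propanoate
Conditions: NaH (1.0 equiv), THF, 0 °C; the anion added slowly to bromomethyl acetate (1.3 equiv), THF, −78 → 0 °C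
Reagents that add atoms: bromomethyl acetate, CC(=O)OCBr
Why: SN2 C-alkylation of the stabilised phosphonoacetate carbanion by the highly reactive acyloxymethyl bromide, with inverse addition keeping the carbanion scarce so that the product is not deprotonated.

Step 14
Reactants: 21 tert-butyl 3-acetoxy-2-(diethoxyphosphoryl)propanoate
Product: 22 3-acetoxy-2-(diethoxyphosphoryl)propanoic acid
Conditions: TFA/CH2Cl2 (1:4), 0 °C → rt
Reagents that add atoms: none
Why: Acidolysis of the tert-butyl ester (loss of 2-methylpropene) should leave the ethyl phosphonate and the acetate intact.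

Step 15
Reactants: 19 (3S,4Z,6S)-10-bromo-1,1-diethoxy-4-methyl-6-[(methylsulfonyl)oxy]-7-oxoundeca-4,10-dien-3-yl acetate; 22 3-acetoxy-2-(diethoxyphosphoryl)propanoic acid
Product: 24 {(5R)-5-[(1Z,3S)-3-acetoxy-5,5-diethoxy-2-methylpent-1-en-1-yl]-4-(3-bromobut-3-en-1-yl)-2-oxo-2,5-dihydrofuran-3-yl}methyl acetate, via phosphonoacetate ester 23 (not isolated)
Conditions: 22 (1.5 equiv), Cs2CO3 (0.75 equiv), DMF, 0 °C → rt; then CsOAc (3 equiv), Cs2CO3 (1.1 equiv), 0 °C
Reagents that add atoms: none
Why: The caesium carboxylate of 22 displaces the C6 mesylate of 19 by SN2, forming the lactone O–C6 bond with inversion (6S to 6R) and giving ester 23; carbonate then deprotonates the phosphonate α-carbon (C11), which adds to the C7 ketone and expels diethyl phosphate to form the C7=C11 bond. The closest known reaction type is the one-pot butenolide annulation of α-halo or α-sulfonyloxy ketones with phosphonoacetic acid salts (carboxylate alkylation, then intramolecular Horner–Wadsworth–Emmons olefination). The five-membered ring closes by 5-exo-trig attack of the carbanion on the ketone carbonyl, followed by syn-elimination from the oxaphosphetane. The only stereocentre formed, C6, is controlled by the configuration of the mesylate through inversion, and the C3 acetate is a spectator. The step needs substitution at C6 over SN2′ attack at C4 and over enolisation, which the α-carbonyl activation of C6, the fully substituted C4 terminus and the weakly basic carboxylate should secure, and it needs closure onto the C7 ketone, the only carbonyl within reach of the carbanion. Loss of acetate from the carbanion by β-elimination should not be destructive, because the phosphonoacrylate ester formed can re-add acetate from the CsOAc buffer and return to the same carbanion, which the irreversible olefination drains.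

Step 16
Reactants: 24 {(5R)-5-[(1Z,3S)-3-acetoxy-5,5-diethoxy-2-methylpent-1-en-1-yl]-4-(3-bromobut-3-en-1-yl)-2-oxo-2,5-dihydrofuran-3-yl}methyl acetate
Product: 25 {(5R)-5-[(1Z,3S)-3-acetoxy-2-methyl-5-oxopent-1-en-1-yl]-4-(3-bromobut-3-en-1-yl)-2-oxo-2,5-dihydrofuran-3-yl}methyl acetate
Conditions: Amberlyst-15, acetone/H2O (20:1), rt; filtered and used directly
Reagents that add atoms: water, O
Why: Mild acid-catalysed acetal hydrolysis unmasks the C1 aldehyde under conditions that should be too gentle to eliminate the β-acetoxy group or touch the esters.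

Step 17
Reactants: 25 {(5R)-5-[(1Z,3S)-3-acetoxy-2-methyl-5-oxopent-1-en-1-yl]-4-(3-bromobut-3-en-1-yl)-2-oxo-2,5-dihydrofuran-3-yl}methyl acetate
Product: 26 [(9S,10Z,11aR)-9-acetoxy-7-hydroxy-10-methyl-6-methylidene-2-oxo-2,4,5,6,7,8,9,11a-octahydrocyclodeca[b]furan-3-yl]methyl acetate
Conditions: CrCl2 (10 equiv), NiCl2 (0.1 equiv), DMSO/THF (3:1), rt, slow addition to 0.003 M
Reagents that add atoms: none
Why: Nozaki–Hiyama–Kishi reaction, in which zerovalent nickel inserts into the C–Br bond and transmetalation gives a vinyl species of trivalent chromium that adds only to the aldehyde, closing the ten-membered ring at C1–C10; the C1 carbinol should form as an epimer mixture that step 18 removes.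

Step 18
Reactants: 26 [(9S,10Z,11aR)-9-acetoxy-7-hydroxy-10-methyl-6-methylidene-2-oxo-2,4,5,6,7,8,9,11a-octahydrocyclodeca[b]furan-3-yl]methyl acetate
Product: 27 [(9S,10Z,11aR)-9-acetoxy-10-methyl-6-methylidene-2,7-dioxo-2,4,5,6,7,8,9,11a-octahydrocyclodeca[b]furan-3-yl]methyl acetate
Conditions: Dess–Martin periodinane, NaHCO3, CH2Cl2, 0 °C → rt
Reagents that add atoms: none
Why: Dess–Martin oxidation of the secondary allylic alcohol gives the α-methylene ketone under buffered, near-neutral conditions that should not eliminate the β-acetoxy group or epimerise C6.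

Compound list

1 | ethyl 3,3-diethoxypropanoate | CCOC(=O)CC(OCC)OCC | starting material
2 | isopropenylmagnesium bromide | CC(=C)[Mg]Br | starting material
3 | 3,3-diethoxypropanal | CCOC(CC=O)OCC | intermediate
4 | (±)-1,1-diethoxy-4-methylpent-4-en-3-ol | CCOC(OCC)CC(O)C(C)=C | intermediate
5 | (S)-1,1-diethoxy-4-methylpent-4-en-3-ol | CCOC(OCC)C[C@H](O)C(C)=C | intermediate
6 | (S)-3-hydroxydihydrofuran-2(3H)-one | O[C@H]1CCOC1=O | starting material
7 | (S)-3-[(tert-butyldimethylsilyl)oxy]dihydrofuran-2(3H)-one | CC(C)(C)[Si](C)(C)O[C@H]1CCOC1=O | intermediate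
8 | (S)-2-[(tert-butyldimethylsilyl)oxy]-4-(phenylselanyl)butanoic acid | CC(C)(C)[Si](C)(C)O[C@@H](CC[Se]c1ccccc1)C(=O)O | intermediate
9 | (2S)-2-[(tert-butyldimethylsilyl)oxy]-4-(phenylseleninyl)butanoic acid (selenoxide, either configuration at selenium) | CC(C)(C)[Si](C)(C)O[C@@H](CC[Se](=O)c1ccccc1)C(=O)O | intermediate
10 | (S)-2-[(tert-butyldimethylsilyl)oxy]but-3-enoic acid | CC(C)(C)[Si](C)(C)O[C@@H](C=C)C(=O)O | intermediate
11 | (S)-1,1-diethoxy-4-methylpent-4-en-3-yl (S)-2-[(tert-butyldimethylsilyl)oxy]but-3-enoate | CCOC(OCC)C[C@H](OC(=O)[C@@H](O[Si](C)(C)C(C)(C)C)C=C)C(C)=C | intermediate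
12 | (3S,6S)-3-[(tert-butyldimethylsilyl)oxy]-6-(2,2-diethoxyethyl)-5-methyl-3,6-dihydro-2H-pyran-2-one | CCOC(OCC)C[C@@H]1OC(=O)[C@@H](O[Si](C)(C)C(C)(C)C)C=C1C | intermediate
13 | 3-bromobut-3-en-1-ol | OCCC(Br)=C | starting material
14 | 2,4-dibromobut-1-ene | BrCCC(Br)=C | intermediate
15 | (3-bromobut-3-en-1-yl)magnesium bromide | Br[Mg]CCC(Br)=C | intermediate
16 | (3S,4Z,6S)-10-bromo-6-[(tert-butyldimethylsilyl)oxy]-1,1-diethoxy-3-hydroxy-4-methylundeca-4,10-dien-7-one | CC(C)(C)[Si](C)(C)O[C@H](C(=O)CCC(Br)=C)/C=C(/C)[C@@H](O)CC(OCC)OCC | intermediate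
17 | (3S,4Z,6S)-10-bromo-6-[(tert-butyldimethylsilyl)oxy]-1,1-diethoxy-4-methyl-7-oxoundeca-4,10-dien-3-yl acetate | CC(C)(C)[Si](C)(C)O[C@H](C(=O)CCC(Br)=C)/C=C(/C)[C@@H](OC(C)=O)CC(OCC)OCC | intermediate
18 | (3S,4Z,6S)-10-bromo-1,1-diethoxy-6-hydroxy-4-methyl-7-oxoundeca-4,10-dien-3-yl acetate | O[C@H](C(=O)CCC(Br)=C)/C=C(/C)[C@@H](OC(C)=O)CC(OCC)OCC | intermediate
19 | (3S,4Z,6S)-10-bromo-1,1-diethoxy-4-methyl-6-[(methylsulfonyl)oxy]-7-oxoundeca-4,10-dien-3-yl acetate | CS(=O)(=O)O[C@H](C(=O)CCC(Br)=C)/C=C(/C)[C@@H](OC(C)=O)CC(OCC)OCC | intermediate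
20 | tert-butyl 2-(diethoxyphosphoryl)acetate | CCOP(=O)(OCC)CC(=O)OC(C)(C)C | starting material
21 | tert-butyl 3-acetoxy-2-(diethoxyphosphoryl)propanoate (racemic) | CCOP(=O)(OCC)C(COC(C)=O)C(=O)OC(C)(C)C | intermediate
22 | 3-acetoxy-2-(diethoxyphosphoryl)propanoic acid (racemic) | CCOP(=O)(OCC)C(COC(C)=O)C(=O)O | intermediate
23 | (3S,4Z,6R)-3-acetoxy-10-bromo-1,1-diethoxy-4-methyl-7-oxoundeca-4,10-dien-6-yl 3-acetoxy-2-(diethoxyphosphoryl)propanoate (both epimers at the phosphonate carbon) | CCOP(=O)(OCC)C(COC(C)=O)C(=O)O[C@@H](C(=O)CCC(Br)=C)/C=C(/C)[C@@H](OC(C)=O)CC(OCC)OCC | intermediate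
24 | {(5R)-5-[(1Z,3S)-3-acetoxy-5,5-diethoxy-2-methylpent-1-en-1-yl]-4-(3-bromobut-3-en-1-yl)-2-oxo-2,5-dihydrofuran-3-yl}methyl acetate | CC(=O)OCC1=C(CCC(Br)=C)[C@@H](/C=C(/C)[C@@H](OC(C)=O)CC(OCC)OCC)OC1=O | intermediate
25 | {(5R)-5-[(1Z,3S)-3-acetoxy-2-methyl-5-oxopent-1-en-1-yl]-4-(3-bromobut-3-en-1-yl)-2-oxo-2,5-dihydrofuran-3-yl}methyl acetate | CC(=O)OCC1=C(CCC(Br)=C)[C@@H](/C=C(/C)[C@@H](OC(C)=O)CC=O)OC1=O | intermediate
26 | [(9S,10Z,11aR)-9-acetoxy-7-hydroxy-10-methyl-6-methylidene-2-oxo-2,4,5,6,7,8,9,11a-octahydrocyclodeca[b]furan-3-yl]methyl acetate (both carbinol epimers) | C=C1CCC2=C(COC(C)=O)C(=O)O[C@@H]2/C=C(/C)[C@@H](OC(C)=O)CC1O | intermediate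
27 | [(9S,10Z,11aR)-9-acetoxy-10-methyl-6-methylidene-2,7-dioxo-2,4,5,6,7,8,9,11a-octahydrocyclodeca[b]furan-3-yl]methyl acetate | C=C1CCC2=C(COC(C)=O)C(=O)O[C@@H]2/C=C(/C)[C@@H](OC(C)=O)CC1=O | target

Total step count: 18.
Longest linear sequence: 13 steps (steps 3, 4, 5, 6, 7, 9, 10, 11, 12, 15, 16, 17, 18, from compound 6).

Steps most likely to fail

Step 15. What may go wrong is β-elimination of acetate from the phosphonate carbanion outrunning ring closure without productive re-addition. Configuration at C6 may also be lost, by enolisation of the mesyloxy ketone before substitution or by γ-deprotonation of the butenolide afterwards. The fallback sets out from mesylate 19 and forms the two bonds in separate steps without a phosphonate. Displacement with caesium acrylate (acrylic acid, Cs2CO3, DMF, 0 °C) should give the inverted (3S,4Z,6R)-acrylate ester F1. An intramolecular Morita–Baylis–Hillman reaction onto the C7 ketone (DABCO or PMe3, THF) would close the lactone as the α-methylene-β-hydroxy-γ-butyrolactone F2. Acetylation (Ac2O, DMAP, Et3N) to the tertiary allylic acetate F3 and amine-catalysed 1,3-transposition of the acetoxy group (DABCO, THF, 60 °C) should give the conjugated butenolide, so the fallback comes back to the route at compound 24.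

Step 17. What may go wrong is intermolecular coupling outpacing closure of the ten-membered ring, slow oxidative addition of the 2-bromoalkene, or nickel insertion into the activated allylic acetate. The fallback sets out from aldehyde 25 and closes the ring by acylation instead of carbonyl addition. Palladium-catalysed stannylation ((Me3Sn)2, Pd(PPh3)4, toluene, 80 °C) would give the vinylstannane aldehyde F4. Pinnick oxidation (NaClO2, NaH2PO4, 2-methylbut-2-ene, t-BuOH/H2O) would give the vinylstannane acid F5. Neutral conversion with 1-chloro-N,N,2-trimethylprop-1-en-1-amine (Ghosez reagent) would give the acid chloride F6. An intramolecular acyl Stille coupling (Pd2(dba)3, tri(2-furyl)phosphine, toluene, high dilution) would then form the C1–C10 bond at the ketone oxidation level, so the fallback comes back to the route at compound 27 and step 18 is not needed.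

Step 9. What may go wrong is enolisation of the lactone by the organometallic (epimerising C6), double addition, or decomposition of the bromobutenyl Grignard reagent before it is used. The fallback sets out from lactone 12 and builds the side chain by enolate alkylation. Mono-addition of MeLi (1.05 equiv, THF, −78 °C) would give the methyl ketone (3S,4Z,6S)-6-[(tert-butyldimethylsilyl)oxy]-1,1-diethoxy-3-hydroxy-4-methyloct-4-en-7-one F7. Double deprotonation with LiN(iPr)2 (2.2 equiv, THF, −78 °C; alkoxide plus the kinetic enolate on the methyl side) and alkylation with 2,3-dibromopropene would install C9, C10 and C14, so the fallback comes back to the route at compound 16.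

Further compounds
F1 | step 15 | (3S,4Z,6R)-3-acetoxy-10-bromo-1,1-diethoxy-4-methyl-7-oxoundeca-4,10-dien-6-yl acrylate | C=CC(=O)O[C@@H](C(=O)CCC(Br)=C)/C=C(/C)[C@@H](OC(C)=O)CC(OCC)OCC
F2 | step 15 | (5R)-5-[(1Z,3S)-3-acetoxy-5,5-diethoxy-2-methylpent-1-en-1-yl]-4-(3-bromobut-3-en-1-yl)-4-hydroxy-3-methylidenedihydrofuran-2(3H)-one (either configuration at the carbinol carbon) | C=C1C(=O)O[C@H](/C=C(/C)[C@@H](OC(C)=O)CC(OCC)OCC)C1(O)CCC(Br)=C
F3 | step 15 | (5R)-5-[(1Z,3S)-3-acetoxy-5,5-diethoxy-2-methylpent-1-en-1-yl]-4-(3-bromobut-3-en-1-yl)-3-methylidene-2-oxotetrahydrofuran-4-yl acetate | C=C1C(=O)O[C@H](/C=C(/C)[C@@H](OC(C)=O)CC(OCC)OCC)C1(OC(C)=O)CCC(Br)=C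
F4 | step 17 | {(5R)-5-[(1Z,3S)-3-acetoxy-2-methyl-5-oxopent-1-en-1-yl]-2-oxo-4-[3-(trimethylstannyl)but-3-en-1-yl]-2,5-dihydrofuran-3-yl}methyl acetate | CC(=O)OCC1=C(CCC(=C)[Sn](C)(C)C)[C@@H](/C=C(/C)[C@@H](OC(C)=O)CC=O)OC1=O
F5 | step 17 | (3S,4Z)-3-acetoxy-5-{(2R)-4-(acetoxymethyl)-5-oxo-3-[3-(trimethylstannyl)but-3-en-1-yl]-2,5-dihydrofuran-2-yl}-4-methylpent-4-enoic acid | CC(=O)OCC1=C(CCC(=C)[Sn](C)(C)C)[C@@H](/C=C(/C)[C@@H](OC(C)=O)CC(=O)O)OC1=O
F6 | step 17 | (3S,4Z)-3-acetoxy-5-{(2R)-4-(acetoxymethyl)-5-oxo-3-[3-(trimethylstannyl)but-3-en-1-yl]-2,5-dihydrofuran-2-yl}-4-methylpent-4-enoyl chloride | CC(=O)OCC1=C(CCC(=C)[Sn](C)(C)C)[C@@H](/C=C(/C)[C@@H](OC(C)=O)CC(=O)Cl)OC1=O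
F7 | step 9 | (3S,4Z,6S)-6-[(tert-butyldimethylsilyl)oxy]-1,1-diethoxy-3-hydroxy-4-methyloct-4-en-7-one | CC(C)(C)[Si](C)(C)O[C@H](C(C)=O)/C=C(/C)[C@@H](O)CC(OCC)OCC
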